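The constants are assumed, and the outcome is calculated.

Target cannot stay ahead of its isomer: with an equilibrium constant of 1.0 the two tend to half each, and the reckoning below is measured from that split.

    initiator → 2 initiating radical (k1 = 0.00220 s⁻¹)
    substrate + initiating radical → capped initiator + first chain carrier (k2 = 1.44 × 10⁷ M⁻¹ s⁻¹)
    partner + first chain carrier → target + second chain carrier (k3 = 1.43 × 10⁷ M⁻¹ s⁻¹)
    substrate + second chain carrier → by-product + first chain carrier (k4 = 6.28 × 10⁵ M⁻¹ s⁻¹)
    2 first chain carrier → ended chains A (k5 = 1.4 × 10⁹ M⁻¹ s⁻¹)
    2 second chain carrier → ended chains B (k6 = 1 × 10⁸ M⁻¹ s⁻¹)
    target ⇌ isomer of the product (K7 = 1.0, k7 = 0.00558 s⁻¹)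

common to all: initiator 10 mol%
- Thursday's: substrate 0.020 M (fed, over 1.60 min); partner 1.30 equiv; time 2.0 min; all but substrate at the start; substrate goes in evenly over 1.60 min, the run ends at 2.0 min
- Sunday's: substrate 0.020 M; partner 1.30 equiv (fed, over 1.60 min); time 2.0 min; a stirred flask in which partner is dosed at a steady rate over 1.60 min without added volume, worked up at 2.0 min
- Friday's: substrate 0.020 M; partner 1.30 equiv; time 2.0 min; a closed flask charged with all of it at once and left for 2.0 min
- Tuesday's: substrate 0.020 M; partner 1.30 equiv; a single well-mixed tank run continuously and read at steady state, 2.0 min in it on average

- percent here means substrate units held: one ended chains A counts as two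
- a doubled species enters its step squared and goes two at a time
- the stated concentrations are those of everything mixed, before any reaction; amounts are the same in each set-up
- the feed brings no volume worth counting
- run time (Thursday's): 2.0 min

- the set-up with the highest amount of target at the outlet or at the end, in percent of the substrate put in ("none" if the first two lie within 2 percentage points) (Thursday's / Sunday's / Friday's / Tuesday's / none)
- amount of target at the outlet or at the end, in percent of the substrate put in, Thursday's
- amount of target at the outlet or at the end, in percent of the substrate put in, Sunday's
- amount of target at the outlet or at the end, in percent of the substrate put in, Friday's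
- amount of target at the outlet or at the end, in percent of the substrate put in, Tuesday's

The quick number requested rests on the relaxation half-life of the target and isomer pair, 62.1 s, the time in which step 7, run both ways, halves the excess of target over the even split. A batch of target of a given age is then still target by a share of 0.5 plus 0.5 times the excess factor left at that age. In Friday's and Thursday's, where partner stands in the flask from the start, step 4 is the slower propagation: reckoned at full charges it runs at 12600 s⁻¹ against 3.72 × 10⁵ s⁻¹ for step 3, so the second chain carrier is the resting state in those two flasks. For those two flasks, balancing initiation against the termination of that carrier gives 2.10 × 10⁻⁷ M, and so a substrate half-life of 5.26 s, far shorter than the relaxation half-life, which makes a batch's age there the time since its substrate met the chain.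

Friday's target forms at the start, so its excess factor is 0.262 and its share 63.1%. Thursday's forms evenly during dosing, which averages the factor to 0.469 and gives 73.5%. Sunday's, with its partner fed and so outside that comparison of rates, is taken to form target evenly until one equivalent of partner is in, at 1.23 min, with factor 0.407 and share 70.3%. Tuesday's spread of ages gives factor 0.427, and because unconverted substrate is not subtracted its figure is a ceiling, 71.4%. The reckoned winner is Thursday's.

The hunch sent with the request is the forecast: 75.5%, 68.5%, 64.3% and 66.8% in the order of the questions, with Thursday's best, holding that “the yield is set mainly by how long target sits isomerising towards the 1:1 equilibrium”. Its Thursday's figure is higher than the reckoned one, and its Tuesday's figure lower.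

The simulation gives 75.5%, 68.8%, 64.3% and 66.8% in the same order, with Thursday's highest. A neighbour of Friday's flask is charged with 0.330 equiv of partner, which makes partner the limiting reagent. Multiplying that charge by Friday's share gives 20.8% target. At 2.00 min that flask holds 0% of its partner, 62% of its substrate, 12.1% isomer and 20.9% target.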